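Per second, the transfer of gas can deliver 0.0292 /s of the charge into a solution kept empty, which over 50 s comes to 146%. Everything below runs in fractions of the charge: a for substrate, p for target.

    gas phase ⇌ dissolved gas, rate k1*(csat - [dissolved gas]) (k1 = 0.10 /s, csat = 35 mM)
    substrate + dissolved gas → target (k2 = 2.8 /M/s)
    dissolved gas + target → over-reacted product (k3 = 3.6 /M/s)
    target → over-reaction product (k4 = 0.0022 /s)
    substrate ⇌ dormant form (K5 = 1.1, k5 = 0.014 /s)

substrate 0.12 M; gas phase 35 mM (held); time 50 s

- at the start none of the gas is dissolved
- run time (flask): 50 s

- target at 50 s, in percent of the substrate charged
- concentration of dissolved gas in solution at 50 s, in percent of saturation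

What should be watched in this flask? Dissolved gas.

Why that one? At the charged concentrations the half-life of dissolved gas by the second step of the scheme alone is 2.1 s, shorter than the 50 s of the run, so I reckon dissolved gas as quasi-steady.

At what level does it stand? Set transfer in equal to use. Substrate at full charge has a gas demand of 0.336 /s and target at full charge one of 0.432 /s. The saturation share, the transfer coefficient 0.10 /s divided by the sum of itself, 0.336 /s times a and 0.432 /s times p, is then 22.9% for the fresh charge.

But a and p move. Does that figure hold? No. A fraction passing from substrate to target raises the sum, since target demands more than substrate. A fraction passing to dormant form or over-reacted product takes its term out of the sum. I expect that second loss to win, and I commit to a share above 22.9% at 50 s. My reckoning stops there, with no hand figure for target.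

The forecast gives 20.5% of target and 41% of saturation, on the ground that “Gas transfer is limiting”. The simulation gives 20.9% and 37.8%.

In this flask substrate fell from 87.4% at 5.00 s to 43.1% at 25.0 s while the step to target brought target to 24.3%. By 50.0 s dissolved gas and target had lifted over-reacted product from 11.6% to 35.8%, with target down to 20.9%. The fractions at 50.0 s in this flask reckon to a saturation share of 39.8%, against 37.8% simulated. In the neighbour flask with 0.048 M of substrate, 7.51% and 11.9% of its own charge reckon to 76.5%, and its dissolved gas stood at 70.1% of saturation.

(Its constants were set for the occasion; no experiment stands behind them.)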